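**Retrosynthetic overview**

1. Endgame on the trans-hydrindanone: esterify C1–OH and C6–OH with (R)-2-methylbutanoic acid and C5–OH with (Z)-3-methylpent-2-enoic acid, after SeO2 allylic hydroxylation at C6 and hydroxyl-directed epoxidation of the C4 isopropenyl group.
2. Six-membered ring (formed second): C4–C5 bond by a type 1 carbonyl-ene closure (citronellal-to-isopulegol type) of a C5 aldehyde onto a 2-methylprop-1-enyl group. The aldehyde carbon comes from a formaldehyde ene reaction on the C7a isopropenyl group.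
3. Five-membered ring (formed first): C1–C7a bond by a desymmetrizing intramolecular carbonyl-ene reaction of an acyclic α-keto aldehyde onto one of two 2-methylprop-1-enyl groups on the future C3a.
4. Acyclic precursor: Evans syn-aldol (sets C3 and the side-chain carbinol), 1,4-addition of an alkenyl Grignard reagent to a dienoyl imide, and a dithiane acyl anion for C1.
5. Enabling feature: C1(O)–C7a(H)–C7(=CH2) beside the C2 ketone of the five-membered ring is a homoallylic alcohol on a 1,1-disubstituted alkene (the ene retron). C3a sits between two CH–C(=CH2) units (C7a–C7 in the six-membered ring and C4–oxirane carbon), so it can start as a symmetric bis(2-methylprop-1-enyl)methine.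

Key step: step 9

Remark on the chemistry: locants follow octahydro-1H-indene numbering (C1 acyloxy carbon next to the ketone, C2 C=O, C3, C3a, C4 oxiranyl-bearing, C5, C6, C7 =CH2, C7a). The 2-methylbutanoyl groups of the target are (R); (R)-2-methylbutanoic acid and (4R)-4-benzyl-1,3-oxazolidin-2-one are taken as commercial.

**Route**

Step 1
Reactants: 1 3-methylbut-2-enal; 2 malonic acid
Product: 3 (2E)-5-methylhexa-2,4-dienoic acid
Conditions: pyridine, piperidine (cat.), 90 °C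
Reagents that add atoms: none
Why: Doebner–Knoevenagel condensation with decarboxylation should give the E-dienoic acid.

Step 2
Reactants: 3 (2E)-5-methylhexa-2,4-dienoic acid; 4 (4R)-4-benzyl-1,3-oxazolidin-2-one
Product: 6 (4R)-4-benzyl-3-[(2E)-5-methylhexa-2,4-dienoyl]-1,3-oxazolidin-2-one, via mixed pivalic anhydride 5 (not isolated)
Conditions: PivCl, Et3N, THF, −20 °C; then 4, LiCl, rt
Reagents that add atoms: none
Why: N-acylation of the oxazolidinone through the mixed anhydride under LiCl/Et3N activation; no stereocentre is touched.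

Step 3
Reactants: 6 (4R)-4-benzyl-3-[(2E)-5-methylhexa-2,4-dienoyl]-1,3-oxazolidin-2-one; 7 (2-methylprop-1-en-1-yl)magnesium bromide
Product: 8 (4R)-4-benzyl-3-[5-methyl-3-(2-methylprop-1-en-1-yl)hex-4-enoyl]-1,3-oxazolidin-2-one
Conditions: CuBr·SMe2 (30 mol %), THF/Me2S, −40 → −10 °C; sat. NH4Cl
Reagents that add atoms: none
Why: Copper-catalysed conjugate addition to the N-enoyl imide should go 1,4 because 1,6-attack would have to build a quaternary carbon; C-3 then carries two identical alkenyl groups, so no stereocentre arises.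

Step 4
Reactants: 8 (4R)-4-benzyl-3-[5-methyl-3-(2-methylprop-1-en-1-yl)hex-4-enoyl]-1,3-oxazolidin-2-one; 9 acetaldehyde
Product: 11 (4R)-4-benzyl-3-[(2R)-2-[(1S)-1-hydroxyethyl]-5-methyl-3-(2-methylprop-1-en-1-yl)hex-4-enoyl]-1,3-oxazolidin-2-one, via Z-boron enolate 10 (not isolated)
Conditions: Bu2BOTf, i-Pr2NEt, CH2Cl2, 0 °C; then 9, −78 → 0 °C; pH 7 buffer, MeOH, H2O2
Reagents that add atoms: none
Why: Evans syn-aldol: the Z-enolate reacts through a Zimmerman–Traxler chair on the face away from the benzyl group, which with the (R)-auxiliary should set the future C3 as R and the carbinol as S (syn).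

Step 5
Reactants: 11 (4R)-4-benzyl-3-[(2R)-2-[(1S)-1-hydroxyethyl]-5-methyl-3-(2-methylprop-1-en-1-yl)hex-4-enoyl]-1,3-oxazolidin-2-one
Product: 12 (2R)-2-[(1S)-1-hydroxyethyl]-N-methoxy-N,5-dimethyl-3-(2-methylprop-1-en-1-yl)hex-4-enamide
Conditions: MeNHOMe·HCl, AlMe3, CH2Cl2, −10 → 0 °C
Reagents that add atoms: N,O-dimethylhydroxylamine hydrochloride, CNOC.Cl
Why: Aluminium-amide transamination of the aldol imide, helped by the free β-hydroxyl, should give the Weinreb amide without epimerization and return the auxiliary.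

Step 6
Reactants: 12 (2R)-2-[(1S)-1-hydroxyethyl]-N-methoxy-N,5-dimethyl-3-(2-methylprop-1-en-1-yl)hex-4-enamide; 13 1,3-dithiane
Product: 14 (2R)-1-(1,3-dithian-2-yl)-2-[(1S)-1-hydroxyethyl]-5-methyl-3-(2-methylprop-1-en-1-yl)hex-4-en-1-one
Conditions: 13, n-BuLi, THF, −30 °C; then 12, −78 → −30 °C (3 equiv of the lithio reagent)
Reagents that add atoms: none
Why: Corey–Seebach acyl-anion addition in a Weinreb ketone synthesis; the chelated tetrahedral intermediate stops over-addition and the product is held as its dithiane anion, so the α-stereocentre should survive.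

Step 7
Reactants: 14 (2R)-1-(1,3-dithian-2-yl)-2-[(1S)-1-hydroxyethyl]-5-methyl-3-(2-methylprop-1-en-1-yl)hex-4-en-1-one
Product: 15 (2S,3R)-3-(1,3-dithiane-2-carbonyl)-6-methyl-4-(2-methylprop-1-en-1-yl)hept-5-en-2-yl acetate
Conditions: Ac2O, pyridine, DMAP (5 mol %), CH2Cl2, 0 °C
Reagents that add atoms: acetic anhydride, CC(=O)OC(C)=O
Why: Standard O-acetylation installs the acetate of the target early; kept cold to avoid β-elimination.

Step 8
Reactants: 15 (2S,3R)-3-(1,3-dithiane-2-carbonyl)-6-methyl-4-(2-methylprop-1-en-1-yl)hept-5-en-2-yl acetate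
Product: 16 (2S,3R)-6-methyl-4-(2-methylprop-1-en-1-yl)-3-(2-oxoacetyl)hept-5-en-2-yl acetate
Conditions: MeI, CaCO3, MeCN/H2O (9:1), rt → 40 °C; used crude after azeotropic drying
Reagents that add atoms: water, O
Why: Alkylative hydrolysis of the dithiane unmasks the α-keto aldehyde without touching the trisubstituted alkenes or the β-acetoxy ketone.

Step 9
Reactants: 16 (2S,3R)-6-methyl-4-(2-methylprop-1-en-1-yl)-3-(2-oxoacetyl)hept-5-en-2-yl acetate
Product: 17 (1S)-1-[(1R,2R,3S,4R)-4-hydroxy-2-(2-methylprop-1-en-1-yl)-5-oxo-3-(prop-1-en-2-yl)cyclopentyl]ethyl acetate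
Conditions: Yb(OTf)3 (10 mol %), 4 Å molecular sieves, CH2Cl2, 0 °C → rt
Reagents that add atoms: none
Why: The Lewis-acid-activated aldehyde carbon (C1) bonds to the CH carbon of one 2-methylprop-1-enyl group (future C7a) while an allylic methyl hydrogen moves to the carbonyl oxygen through a six-membered, concerted but asynchronous ene transition state, giving the α-ketol and an isopropenyl group. The closest known reactions are the type 1 intramolecular carbonyl-ene cyclization of 6-methylhept-5-enals to 2-isopropenylcyclopentanols and the ene reactions of glyoxylate-type 1,2-dicarbonyl enophiles. The cyclopentanone closes in a 5-exo-trig mode through C1–C7a, the C2 ketone being the activating group and a ring member. The C3 stereocentre from the aldol relays to three new centres: the acetoxyethyl group sits pseudo-equatorial, so the alkenyl group that does not react ends trans to it (fixing C3a by choice between two diastereotopic groups); allylic 1,3-strain holds C3a–H in the plane of the reacting alkene, so the new isopropenyl at C7a ends trans to the C3a substituent; and the cyclic hydrogen transfer forces the C1 oxygen and the isopropenyl group cis. The step needs group selectivity, the cis C1–O/C7a relationship and survival of the β-acetoxy ketone; the single pre-set centre, the concerted pathway under a mild non-nucleophilic Lewis acid and low temperature should secure them.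

Step 10
Reactants: 17 (1S)-1-[(1R,2R,3S,4R)-4-hydroxy-2-(2-methylprop-1-en-1-yl)-5-oxo-3-(prop-1-en-2-yl)cyclopentyl]ethyl acetate; 18 (2R)-2-methylbutanoic acid
Product: 19 (1R,3R,4R,5S)-3-[(1S)-1-(acetyloxy)ethyl]-4-(2-methylprop-1-en-1-yl)-2-oxo-5-(prop-1-en-2-yl)cyclopentyl (2R)-2-methylbutanoate
Conditions: DCC, DMAP (10 mol %), CH2Cl2, 0 °C → rt
Reagents that add atoms: none
Why: Steglich esterification caps the α-ketol with retention at C1 and should not racemize the acid.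

Step 11
Reactants: 19 (1R,3R,4R,5S)-3-[(1S)-1-(acetyloxy)ethyl]-4-(2-methylprop-1-en-1-yl)-2-oxo-5-(prop-1-en-2-yl)cyclopentyl (2R)-2-methylbutanoate
Product: 20 (1R,3R,4R,5S)-3-[(1S)-1-(acetyloxy)ethyl]-5-(4-hydroxybut-1-en-2-yl)-4-(2-methylprop-1-en-1-yl)-2-oxocyclopentyl (2R)-2-methylbutanoate
Conditions: (CH2O)n, Me2AlCl (3 equiv), CH2Cl2, −20 → 0 °C
Reagents that add atoms: formaldehyde (as paraformaldehyde), C=O
Why: Lewis-acid-promoted ene reaction of formaldehyde, in which a 1,1-disubstituted alkene should react ahead of the trisubstituted one; hydrogen is taken from the methyl group, so the C7 methylene is regenerated and the chain gains the future C5 carbon.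

Step 12
Reactants: 20 (1R,3R,4R,5S)-3-[(1S)-1-(acetyloxy)ethyl]-5-(4-hydroxybut-1-en-2-yl)-4-(2-methylprop-1-en-1-yl)-2-oxocyclopentyl (2R)-2-methylbutanoate
Product: 21 (1R,3R,4R,5S)-3-[(1S)-1-(acetyloxy)ethyl]-4-(2-methylprop-1-en-1-yl)-2-oxo-5-(4-oxobut-1-en-2-yl)cyclopentyl (2R)-2-methylbutanoate
Conditions: Dess–Martin periodinane, NaHCO3, CH2Cl2, 0 °C
Reagents that add atoms: none
Why: Buffered Dess–Martin oxidation gives the β,γ-unsaturated aldehyde without base, so the alkene should not move into conjugation.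

Step 13
Reactants: 21 (1R,3R,4R,5S)-3-[(1S)-1-(acetyloxy)ethyl]-4-(2-methylprop-1-en-1-yl)-2-oxo-5-(4-oxobut-1-en-2-yl)cyclopentyl (2R)-2-methylbutanoate
Product: 22 (1R,3R,3aR,4S,5R,7aS)-3-[(1S)-1-(acetyloxy)ethyl]-5-hydroxy-7-methylidene-2-oxo-4-(prop-1-en-2-yl)octahydro-1H-inden-1-yl (2R)-2-methylbutanoate
Conditions: ZnBr2, CH2Cl2, 0 °C
Reagents that add atoms: none
Why: Type 1 intramolecular carbonyl-ene reaction (citronellal-to-isopulegol type) closes the six-membered ring on the trans-1,2-disubstituted cyclopentane through a chair in which the zinc-bound oxygen and the developing isopropenyl group are both equatorial, which should give C5–OH and C4–isopropenyl trans to each other and to the ring-fusion bonds.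

Step 14
Reactants: 22 (1R,3R,3aR,4S,5R,7aS)-3-[(1S)-1-(acetyloxy)ethyl]-5-hydroxy-7-methylidene-2-oxo-4-(prop-1-en-2-yl)octahydro-1H-inden-1-yl (2R)-2-methylbutanoate
Product: 23 (1R,3R,3aS,4R,5R,7aS)-3-[(1S)-1-(acetyloxy)ethyl]-5-hydroxy-7-methylidene-4-[(2R)-2-methyloxiran-2-yl]-2-oxooctahydro-1H-inden-1-yl (2R)-2-methylbutanoate
Conditions: VO(acac)2 (5 mol %), t-BuOOH, CH2Cl2, 0 °C → rt
Reagents that add atoms: tert-butyl hydroperoxide, CC(C)(C)OO
Why: Hydroxyl-directed epoxidation of a homoallylic alcohol: the equatorial C5 vanadate reaches only the neighbouring isopropenyl group (the C7 methylene has its π-lobes axial and out of reach), and in the rotamer with =CH2 eclipsing C4–H the oxygen is delivered to the face turned towards C5, which should give the (R)-oxirane.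

Step 15
Reactants: 24 ethyl pent-2-ynoate
Product: 25 ethyl (2Z)-3-methylpent-2-enoate
Conditions: MeLi, CuI, THF, −78 °C; then 24, −78 °C; sat. NH4Cl at −78 °C
Reagents that add atoms: methyllithium (used as lithium dimethylcuprate), C[Li]
Why: Syn-carbocupration of the ynoate and protonation with retention put the new methyl cis to hydrogen, so the ethyl group ends cis to the ester (Z).

Step 16
Reactants: 25 ethyl (2Z)-3-methylpent-2-enoate
Product: 26 (2Z)-3-methylpent-2-enoic acid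
Conditions: LiOH, THF/H2O, rt; then 1 M HCl
Reagents that add atoms: lithium hydroxide, [Li+].[OH-]
Why: Mild saponification should keep the Z-geometry.

Step 17
Reactants: 23 (1R,3R,3aS,4R,5R,7aS)-3-[(1S)-1-(acetyloxy)ethyl]-5-hydroxy-7-methylidene-4-[(2R)-2-methyloxiran-2-yl]-2-oxooctahydro-1H-inden-1-yl (2R)-2-methylbutanoate; 26 (2Z)-3-methylpent-2-enoic acid
Product: 28 (1R,3R,3aS,4R,5R,7aS)-3-[(1S)-1-(acetyloxy)ethyl]-7-methylidene-1-{[(2R)-2-methylbutanoyl]oxy}-4-[(2R)-2-methyloxiran-2-yl]-2-oxooctahydro-1H-inden-5-yl (2Z)-3-methylpent-2-enoate, via mixed trichlorobenzoic anhydride 27 (not isolated)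
Conditions: 26, 2,4,6-trichlorobenzoyl chloride, Et3N, toluene, rt, filter; then 23, DMAP (0.2 equiv), toluene, rt
Reagents that add atoms: none
Why: Yamaguchi esterification of the equatorial C5 alcohol; the pre-formed mixed anhydride and little DMAP should limit Z/E scrambling of the enoate and base exposure of the β-acetoxy ketone.

Step 18
Reactants: 28 (1R,3R,3aS,4R,5R,7aS)-3-[(1S)-1-(acetyloxy)ethyl]-7-methylidene-1-{[(2R)-2-methylbutanoyl]oxy}-4-[(2R)-2-methyloxiran-2-yl]-2-oxooctahydro-1H-inden-5-yl (2Z)-3-methylpent-2-enoate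
Product: 29 (1R,3R,3aS,4R,5S,6R,7aS)-3-[(1S)-1-(acetyloxy)ethyl]-6-hydroxy-7-methylidene-1-{[(2R)-2-methylbutanoyl]oxy}-4-[(2R)-2-methyloxiran-2-yl]-2-oxooctahydro-1H-inden-5-yl (2Z)-3-methylpent-2-enoate
Conditions: SeO2 (0.5 equiv), t-BuOOH, CH2Cl2, rt
Reagents that add atoms: selenium dioxide, O=[Se]=O; tert-butyl hydroperoxide, CC(C)(C)OO
Why: SeO2 allylic hydroxylation (ene reaction, then [2,3]-sigmatropic shift) should attack the ring CH2 (C6) rather than the C7a methine and deliver oxygen pseudo-axially, that is to the β-face cis to C5–O; the oxirane and the electron-poor enoate should be left alone.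

Step 19
Reactants: 29 (1R,3R,3aS,4R,5S,6R,7aS)-3-[(1S)-1-(acetyloxy)ethyl]-6-hydroxy-7-methylidene-1-{[(2R)-2-methylbutanoyl]oxy}-4-[(2R)-2-methyloxiran-2-yl]-2-oxooctahydro-1H-inden-5-yl (2Z)-3-methylpent-2-enoate; 18 (2R)-2-methylbutanoic acid
Product: 30 (1R,3R,3aS,4R,5S,6R,7aS)-3-[(1S)-1-(acetyloxy)ethyl]-7-methylidene-1,6-bis{[(2R)-2-methylbutanoyl]oxy}-4-[(2R)-2-methyloxiran-2-yl]-2-oxooctahydro-1H-inden-5-yl (2Z)-3-methylpent-2-enoate (CNP0169102.1)
Conditions: DCC, DMAP (10 mol %), CH2Cl2, 0 °C → rt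
Reagents that add atoms: none
Why: Steglich esterification of the axial allylic C6 alcohol with retention completes the target.

**Compound list**

1 | 3-methylbut-2-enal | CC(C)=CC=O | starting material
2 | malonic acid | OC(=O)CC(=O)O | starting material
3 | (2E)-5-methylhexa-2,4-dienoic acid | CC(C)=C/C=C/C(=O)O | intermediate
4 | (4R)-4-benzyl-1,3-oxazolidin-2-one | O=C1OC[C@@H](Cc2ccccc2)N1 | starting material
5 | (2E)-5-methylhexa-2,4-dienoic pivalic anhydride | CC(C)=C/C=C/C(=O)OC(=O)C(C)(C)C | intermediate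
6 | (4R)-4-benzyl-3-[(2E)-5-methylhexa-2,4-dienoyl]-1,3-oxazolidin-2-one | CC(C)=C/C=C/C(=O)N1C(=O)OC[C@H]1Cc1ccccc1 | intermediate
7 | (2-methylprop-1-en-1-yl)magnesium bromide | CC(C)=C[Mg]Br | starting material
8 | (4R)-4-benzyl-3-[5-methyl-3-(2-methylprop-1-en-1-yl)hex-4-enoyl]-1,3-oxazolidin-2-one | CC(C)=CC(CC(=O)N1C(=O)OC[C@H]1Cc1ccccc1)C=C(C)C | intermediate
9 | acetaldehyde | CC=O | starting material
10 | dibutylboron Z-enolate of 8 | CCCCB(CCCC)O/C(=C\C(C=C(C)C)C=C(C)C)N1C(=O)OC[C@H]1Cc1ccccc1 | intermediate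
11 | (4R)-4-benzyl-3-[(2R)-2-[(1S)-1-hydroxyethyl]-5-methyl-3-(2-methylprop-1-en-1-yl)hex-4-enoyl]-1,3-oxazolidin-2-one | C[C@H](O)[C@@H](C(C=C(C)C)C=C(C)C)C(=O)N1C(=O)OC[C@H]1Cc1ccccc1 | intermediate
12 | (2R)-2-[(1S)-1-hydroxyethyl]-N-methoxy-N,5-dimethyl-3-(2-methylprop-1-en-1-yl)hex-4-enamide | C[C@H](O)[C@@H](C(C=C(C)C)C=C(C)C)C(=O)N(C)OC | intermediate
13 | 1,3-dithiane | C1CSCSC1 | starting material
14 | (2R)-1-(1,3-dithian-2-yl)-2-[(1S)-1-hydroxyethyl]-5-methyl-3-(2-methylprop-1-en-1-yl)hex-4-en-1-one | C[C@H](O)[C@@H](C(C=C(C)C)C=C(C)C)C(=O)C1SCCCS1 | intermediate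
15 | (2S,3R)-3-(1,3-dithiane-2-carbonyl)-6-methyl-4-(2-methylprop-1-en-1-yl)hept-5-en-2-yl acetate | C[C@H](OC(C)=O)[C@@H](C(C=C(C)C)C=C(C)C)C(=O)C1SCCCS1 | intermediate
16 | (2S,3R)-6-methyl-4-(2-methylprop-1-en-1-yl)-3-(2-oxoacetyl)hept-5-en-2-yl acetate | C[C@H](OC(C)=O)[C@@H](C(C=C(C)C)C=C(C)C)C(=O)C=O | intermediate
17 | (1S)-1-[(1R,2R,3S,4R)-4-hydroxy-2-(2-methylprop-1-en-1-yl)-5-oxo-3-(prop-1-en-2-yl)cyclopentyl]ethyl acetate | C=C(C)[C@@H]1[C@H]([C@H]([C@H](C)OC(C)=O)C(=O)[C@@H]1O)C=C(C)C | intermediate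
18 | (2R)-2-methylbutanoic acid | CC[C@@H](C)C(=O)O | starting material
19 | (1R,3R,4R,5S)-3-[(1S)-1-(acetyloxy)ethyl]-4-(2-methylprop-1-en-1-yl)-2-oxo-5-(prop-1-en-2-yl)cyclopentyl (2R)-2-methylbutanoate | C=C(C)[C@@H]1[C@H]([C@H]([C@H](C)OC(C)=O)C(=O)[C@@H]1OC(=O)[C@H](C)CC)C=C(C)C | intermediate
20 | (1R,3R,4R,5S)-3-[(1S)-1-(acetyloxy)ethyl]-5-(4-hydroxybut-1-en-2-yl)-4-(2-methylprop-1-en-1-yl)-2-oxocyclopentyl (2R)-2-methylbutanoate | C=C(CCO)[C@@H]1[C@H]([C@H]([C@H](C)OC(C)=O)C(=O)[C@@H]1OC(=O)[C@H](C)CC)C=C(C)C | intermediate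
21 | (1R,3R,4R,5S)-3-[(1S)-1-(acetyloxy)ethyl]-4-(2-methylprop-1-en-1-yl)-2-oxo-5-(4-oxobut-1-en-2-yl)cyclopentyl (2R)-2-methylbutanoate | C=C(CC=O)[C@@H]1[C@H]([C@H]([C@H](C)OC(C)=O)C(=O)[C@@H]1OC(=O)[C@H](C)CC)C=C(C)C | intermediate
22 | (1R,3R,3aR,4S,5R,7aS)-3-[(1S)-1-(acetyloxy)ethyl]-5-hydroxy-7-methylidene-2-oxo-4-(prop-1-en-2-yl)octahydro-1H-inden-1-yl (2R)-2-methylbutanoate | C=C1[C@@H]2[C@H]([C@H]([C@H](C)OC(C)=O)C(=O)[C@@H]2OC(=O)[C@H](C)CC)[C@@H](C(C)=C)[C@H](O)C1 | intermediate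
23 | (1R,3R,3aS,4R,5R,7aS)-3-[(1S)-1-(acetyloxy)ethyl]-5-hydroxy-7-methylidene-4-[(2R)-2-methyloxiran-2-yl]-2-oxooctahydro-1H-inden-1-yl (2R)-2-methylbutanoate | C=C1[C@@H]2[C@H]([C@H]([C@H](C)OC(C)=O)C(=O)[C@@H]2OC(=O)[C@H](C)CC)[C@@H]([C@]2(C)CO2)[C@H](O)C1 | intermediate
24 | ethyl pent-2-ynoate | CCC#CC(=O)OCC | starting material
25 | ethyl (2Z)-3-methylpent-2-enoate | CCOC(=O)/C=C(/C)CC | intermediate
26 | (2Z)-3-methylpent-2-enoic acid | OC(=O)/C=C(/C)CC | intermediate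
27 | (2Z)-3-methylpent-2-enoic 2,4,6-trichlorobenzoic anhydride | O=C(/C=C(/C)CC)OC(=O)c1c(Cl)cc(Cl)cc1Cl | intermediate
28 | (1R,3R,3aS,4R,5R,7aS)-3-[(1S)-1-(acetyloxy)ethyl]-7-methylidene-1-{[(2R)-2-methylbutanoyl]oxy}-4-[(2R)-2-methyloxiran-2-yl]-2-oxooctahydro-1H-inden-5-yl (2Z)-3-methylpent-2-enoate | C=C1[C@@H]2[C@H]([C@H]([C@H](C)OC(C)=O)C(=O)[C@@H]2OC(=O)[C@H](C)CC)[C@@H]([C@]2(C)CO2)[C@H](OC(=O)/C=C(/C)CC)C1 | intermediate
29 | (1R,3R,3aS,4R,5S,6R,7aS)-3-[(1S)-1-(acetyloxy)ethyl]-6-hydroxy-7-methylidene-1-{[(2R)-2-methylbutanoyl]oxy}-4-[(2R)-2-methyloxiran-2-yl]-2-oxooctahydro-1H-inden-5-yl (2Z)-3-methylpent-2-enoate | C=C1[C@@H]2[C@H]([C@H]([C@H](C)OC(C)=O)C(=O)[C@@H]2OC(=O)[C@H](C)CC)[C@@H]([C@]2(C)CO2)[C@H](OC(=O)/C=C(/C)CC)[C@@H]1O | intermediate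
30 | (1R,3R,3aS,4R,5S,6R,7aS)-3-[(1S)-1-(acetyloxy)ethyl]-7-methylidene-1,6-bis{[(2R)-2-methylbutanoyl]oxy}-4-[(2R)-2-methyloxiran-2-yl]-2-oxooctahydro-1H-inden-5-yl (2Z)-3-methylpent-2-enoate | C=C1[C@@H]2[C@H]([C@H]([C@H](C)OC(C)=O)C(=O)[C@@H]2OC(=O)[C@H](C)CC)[C@@H]([C@]2(C)CO2)[C@H](OC(=O)/C=C(/C)CC)[C@@H]1OC(=O)[C@H](C)CC | target

**Step count and risks**

Total: 19 steps (17 in the main line, 2 for acid 26). Longest linear sequence: 17 steps (steps 1–14 and 17–19).

Steps most likely to fail: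

Step 9 (key step). What may go wrong: β-elimination of the acetoxy group or epimerization next to the ketone under Lewis acid, and incomplete discrimination between the two diastereotopic alkenyl groups. Fallback: change the protecting-group strategy so that the ene reaction runs thermally on a non-chelating silyl ether that cannot eliminate. It sets out from 14. Silylation (TBSOTf, 2,6-lutidine) should give (2R)-2-[(1S)-1-{[tert-butyl(dimethyl)silyl]oxy}ethyl]-1-(1,3-dithian-2-yl)-5-methyl-3-(2-methylprop-1-en-1-yl)hex-4-en-1-one F1. Alkylative hydrolysis (MeI, CaCO3, aqueous MeCN) should give (3R)-3-[(1S)-1-{[tert-butyl(dimethyl)silyl]oxy}ethyl]-6-methyl-4-(2-methylprop-1-en-1-yl)-2-oxohept-5-enal F2. Heating in toluene at 80 °C without Lewis acid should give (2R,3S,4R,5R)-5-[(1S)-1-{[tert-butyl(dimethyl)silyl]oxy}ethyl]-2-hydroxy-4-(2-methylprop-1-en-1-yl)-3-(prop-1-en-2-yl)cyclopentan-1-one F3. Steglich esterification with 18 should give (1R,3R,4R,5S)-3-[(1S)-1-{[tert-butyl(dimethyl)silyl]oxy}ethyl]-4-(2-methylprop-1-en-1-yl)-2-oxo-5-(prop-1-en-2-yl)cyclopentyl (2R)-2-methylbutanoate F4. HF·pyridine should free (1R,3R,4R,5S)-3-[(1S)-1-hydroxyethyl]-4-(2-methylprop-1-en-1-yl)-2-oxo-5-(prop-1-en-2-yl)cyclopentyl (2R)-2-methylbutanoate F5, and acetylation (Ac2O, pyridine) comes back to the route at 19.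

Step 11. What may go wrong: poor chemoselectivity between the 1,1-disubstituted and the trisubstituted alkene, double addition of formaldehyde, or Lewis-acid damage to the β-acetoxy ketone. Fallback: replace formaldehyde by a glyoxylate ene reaction followed by oxidative decarboxylation. It sets out from 19. Allyl glyoxylate with SnCl4 at −78 °C should react at the 1,1-disubstituted alkene and give prop-2-en-1-yl 4-[(1S,2R,3R,5R)-3-[(1S)-1-(acetyloxy)ethyl]-5-{[(2R)-2-methylbutanoyl]oxy}-2-(2-methylprop-1-en-1-yl)-4-oxocyclopentyl]-2-hydroxypent-4-enoate F6 (carbinol epimers, a centre that is destroyed). Deallylation with Pd(PPh3)4 and morpholine should give the corresponding 2-hydroxypent-4-enoic acid F7. Pb(OAc)4 then cleaves the α-hydroxy acid to the aldehyde, so the fallback comes back to the route at 21 and replaces steps 11 and 12.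

Step 18. What may go wrong: poor facial selectivity in the [2,3]-shift, so that oxygen arrives on the α-face, besides competing attack at the C7a methine and over-oxidation. Fallback: use the epimer with an invertive esterification instead of a retentive one. It sets out from 28. If SeO2/t-BuOOH gives mainly (1R,3R,3aS,4R,5S,6S,7aS)-3-[(1S)-1-(acetyloxy)ethyl]-6-hydroxy-7-methylidene-1-{[(2R)-2-methylbutanoyl]oxy}-4-[(2R)-2-methyloxiran-2-yl]-2-oxooctahydro-1H-inden-5-yl (2Z)-3-methylpent-2-enoate F8, a Mitsunobu reaction with 18 (PPh3, diisopropyl azodicarboxylate, toluene, 0 °C) should invert C6 and come back to the route at 30.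

**Further compounds**

F1 | step 9 | (2R)-2-[(1S)-1-{[tert-butyl(dimethyl)silyl]oxy}ethyl]-1-(1,3-dithian-2-yl)-5-methyl-3-(2-methylprop-1-en-1-yl)hex-4-en-1-one | C[C@H](O[Si](C)(C)C(C)(C)C)[C@@H](C(C=C(C)C)C=C(C)C)C(=O)C1SCCCS1
F2 | step 9 | (3R)-3-[(1S)-1-{[tert-butyl(dimethyl)silyl]oxy}ethyl]-6-methyl-4-(2-methylprop-1-en-1-yl)-2-oxohept-5-enal | C[C@H](O[Si](C)(C)C(C)(C)C)[C@@H](C(C=C(C)C)C=C(C)C)C(=O)C=O
F3 | step 9 | (2R,3S,4R,5R)-5-[(1S)-1-{[tert-butyl(dimethyl)silyl]oxy}ethyl]-2-hydroxy-4-(2-methylprop-1-en-1-yl)-3-(prop-1-en-2-yl)cyclopentan-1-one | C=C(C)[C@@H]1[C@H]([C@H]([C@H](C)O[Si](C)(C)C(C)(C)C)C(=O)[C@@H]1O)C=C(C)C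
F4 | step 9 | (1R,3R,4R,5S)-3-[(1S)-1-{[tert-butyl(dimethyl)silyl]oxy}ethyl]-4-(2-methylprop-1-en-1-yl)-2-oxo-5-(prop-1-en-2-yl)cyclopentyl (2R)-2-methylbutanoate | C=C(C)[C@@H]1[C@H]([C@H]([C@H](C)O[Si](C)(C)C(C)(C)C)C(=O)[C@@H]1OC(=O)[C@H](C)CC)C=C(C)C
F5 | step 9 | (1R,3R,4R,5S)-3-[(1S)-1-hydroxyethyl]-4-(2-methylprop-1-en-1-yl)-2-oxo-5-(prop-1-en-2-yl)cyclopentyl (2R)-2-methylbutanoate | C=C(C)[C@@H]1[C@H]([C@H]([C@H](C)O)C(=O)[C@@H]1OC(=O)[C@H](C)CC)C=C(C)C
F6 | step 11 | prop-2-en-1-yl 4-[(1S,2R,3R,5R)-3-[(1S)-1-(acetyloxy)ethyl]-5-{[(2R)-2-methylbutanoyl]oxy}-2-(2-methylprop-1-en-1-yl)-4-oxocyclopentyl]-2-hydroxypent-4-enoate | C=C(CC(O)C(=O)OCC=C)[C@@H]1[C@H]([C@H]([C@H](C)OC(C)=O)C(=O)[C@@H]1OC(=O)[C@H](C)CC)C=C(C)C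
F7 | step 11 | 4-[(1S,2R,3R,5R)-3-[(1S)-1-(acetyloxy)ethyl]-5-{[(2R)-2-methylbutanoyl]oxy}-2-(2-methylprop-1-en-1-yl)-4-oxocyclopentyl]-2-hydroxypent-4-enoic acid | C=C(CC(O)C(=O)O)[C@@H]1[C@H]([C@H]([C@H](C)OC(C)=O)C(=O)[C@@H]1OC(=O)[C@H](C)CC)C=C(C)C
F8 | step 18 | (1R,3R,3aS,4R,5S,6S,7aS)-3-[(1S)-1-(acetyloxy)ethyl]-6-hydroxy-7-methylidene-1-{[(2R)-2-methylbutanoyl]oxy}-4-[(2R)-2-methyloxiran-2-yl]-2-oxooctahydro-1H-inden-5-yl (2Z)-3-methylpent-2-enoate | C=C1[C@@H]2[C@H]([C@H]([C@H](C)OC(C)=O)C(=O)[C@@H]2OC(=O)[C@H](C)CC)[C@@H]([C@]2(C)CO2)[C@H](OC(=O)/C=C(/C)CC)[C@H]1O
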